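**Retrosynthetic overview**

- Target ⇐ BBr3 demethylation of its hexamethyl ether ⇐ hydrogenolysis of the 5,7-dibromo hexamethyl ether; the two bromines are blocking groups on ring A.
- Dihydrofuran ring (the only ring built, O1–C2 closed last, trans to C3) ⇐ acid cyclization of the carbinol formed by adding a 2,4-dimethoxyphenyl organometallic to a 3-aryl lactol (C2–aryl bond).
- Lactol ⇐ ozonolysis of a 2-(1-arylbut-2-enyl)phenol ⇐ aromatic Claisen [3,3] shift of an (S,E) 1-methyl-3-arylallyl aryl ether, which forms C3–C3a and sets C3 by 1,3-chirality transfer.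
- Ether ⇐ Mitsunobu coupling of the dibromophenol with methyl (R)-lactate (inversion), then ester-to-aldehyde reduction and Horner–Wadsworth–Emmons olefination.
- Dibromophenol ⇐ dibromination of the bibenzyl phenol ⇐ B-alkyl Suzuki coupling of 3-bromo-5-methoxyphenol with hydroborated 4-methoxystyrene; all benzene rings are bought.

Assumption: the target SMILES is read as (2S,3S), i.e. 2,3-trans; 2,4-dimethoxyphenylmagnesium bromide is bought as its THF solution.

**Route**

Step 1
Reactants: 1 4-methoxystyrene; 2 3-bromo-5-methoxyphenol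
Product: 4 3-methoxy-5-[2-(4-methoxyphenyl)ethyl]phenol, via alkylborane 3 (not isolated)
Conditions: 1, 9-BBN, THF, 0 °C → rt; then 2, PdCl2(dppf) (3 mol%), 3 M NaOH (aq), THF, 65 °C; acidic work-up
Reagents that add atoms: none
Why: Anti-Markovnikov hydroboration gives the primary alkylborane, which undergoes B-alkyl Suzuki–Miyaura coupling with the aryl bromide under aqueous base that tolerates the free phenol as its phenoxide.

Step 2
Reactants: 4 3-methoxy-5-[2-(4-methoxyphenyl)ethyl]phenol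
Product: 5 2,4-dibromo-5-methoxy-3-[2-(4-methoxyphenyl)ethyl]phenol
Conditions: NBS (2.05 equiv), MeCN, 0 °C → rt, dark
Reagents that add atoms: N-bromosuccinimide, O=C1CCC(=O)N1Br
Why: Electrophilic aromatic bromination of the doubly activated ring goes to the two positions para to an oxygen (flanking the alkyl chain), so the only ring C–H left is the one between OH and OMe and the later rearrangement has a single ortho terminus.

Step 3
Reactants: 5 2,4-dibromo-5-methoxy-3-[2-(4-methoxyphenyl)ethyl]phenol; 6 methyl (R)-lactate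
Product: 7 methyl (2S)-2-{2,4-dibromo-5-methoxy-3-[2-(4-methoxyphenyl)ethyl]phenoxy}propanoate
Conditions: PPh3, DIAD, THF, 0 °C → rt
Reagents that add atoms: none
Why: Mitsunobu reaction, an SN2 displacement of the activated lactate hydroxyl by the acidic bromophenol with clean inversion, turns the purchased (R) centre into the (S) aryloxy centre.

Step 4
Reactants: 7 methyl (2S)-2-{2,4-dibromo-5-methoxy-3-[2-(4-methoxyphenyl)ethyl]phenoxy}propanoate
Product: 8 (2S)-2-{2,4-dibromo-5-methoxy-3-[2-(4-methoxyphenyl)ethyl]phenoxy}propanal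
Conditions: iBu2AlH (1.1 equiv), CH2Cl2, −78 °C; MeOH, then aq. potassium sodium tartrate; used crude at once
Reagents that add atoms: none
Why: Partial hydride reduction of the α-aryloxy ester stops at the chelated aluminium hemiacetal at −78 °C and releases the aldehyde on work-up without touching the stereocentre, aryl bromides or ethers.

Step 5
Reactants: 8 (2S)-2-{2,4-dibromo-5-methoxy-3-[2-(4-methoxyphenyl)ethyl]phenoxy}propanal; 9 diethyl (3,5-dimethoxybenzyl)phosphonate
Product: 10 1,3-dibromo-4-{[(2S,3E)-4-(3,5-dimethoxyphenyl)but-3-en-2-yl]oxy}-6-methoxy-2-[2-(4-methoxyphenyl)ethyl]benzene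
Conditions: 9 (1.2 equiv), KN(SiMe3)2 (1.15 equiv), THF, −78 °C; then 8, −78 → 0 °C
Reagents that add atoms: none
Why: Horner–Wadsworth–Emmons olefination with a benzylphosphonate anion is strongly E-selective, and pre-forming the anion without excess base and adding the aldehyde cold keeps the α-aryloxy centre intact.

Step 6
Reactants: 10 1,3-dibromo-4-{[(2S,3E)-4-(3,5-dimethoxyphenyl)but-3-en-2-yl]oxy}-6-methoxy-2-[2-(4-methoxyphenyl)ethyl]benzene
Product: 12 4,6-dibromo-2-[(1S,2E)-1-(3,5-dimethoxyphenyl)but-2-en-1-yl]-3-methoxy-5-[2-(4-methoxyphenyl)ethyl]phenol, via ortho-dienone 11 (not isolated)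
Conditions: PhNEt2, 180–190 °C, sealed tube, Ar
Reagents that add atoms: none
Why: Aromatic Claisen rearrangement, a suprafacial [3,3] shift through a chair transition state with the methyl group pseudo-equatorial, forms the C3–C3a bond at the only free ortho carbon with 1,3-chirality transfer (S ether carbon to S benzylic carbon, new alkene E) before the dienone tautomerizes to the phenol.

Step 7
Reactants: 12 4,6-dibromo-2-[(1S,2E)-1-(3,5-dimethoxyphenyl)but-2-en-1-yl]-3-methoxy-5-[2-(4-methoxyphenyl)ethyl]phenol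
Product: 14 (3S)-5,7-dibromo-3-(3,5-dimethoxyphenyl)-4-methoxy-6-[2-(4-methoxyphenyl)ethyl]-2,3-dihydro-1-benzofuran-2-ol (lactol; both C2 epimers), via hydroxy-aldehyde 13 (not isolated)
Conditions: O3, CH2Cl2/MeOH, −78 °C (Sudan Red 7B end point); then Me2S, −78 °C → rt; used crude
Reagents that add atoms: ozone, [O-][O+]=O
Why: Ozonolysis with reductive work-up cleaves the alkene (the spent lactate carbon leaves as acetaldehyde) faster than the brominated phenol or the methoxyarenes react, and the α,α-diaryl aldehyde is trapped at once as the five-membered lactol, which shields the benzylic stereocentre from enolization.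

Step 8
Reactants: 14 (3S)-5,7-dibromo-3-(3,5-dimethoxyphenyl)-4-methoxy-6-[2-(4-methoxyphenyl)ethyl]-2,3-dihydro-1-benzofuran-2-ol; 15 2,4-dimethoxyphenylmagnesium bromide
Product: 17 (2S,3S)-5,7-dibromo-2-(2,4-dimethoxyphenyl)-3-(3,5-dimethoxyphenyl)-4-methoxy-6-[2-(4-methoxyphenyl)ethyl]-2,3-dihydro-1-benzofuran, via diol 16 (not isolated)
Conditions: 15 (3 equiv), anhydrous CeCl3 (3 equiv), THF, −78 °C; then 14, −78 → 0 °C; then 1 M HCl (aq), 0 °C → rt
Reagents that add atoms: none
Why: The weakly basic organocerium reagent adds (1,2-addition) to the aldehyde released from the lactolate, and acid then ionizes the 2,4-dimethoxybenzylic alcohol to a stabilized cation that the phenol captures (SN1 cyclodehydration) anti to the C3 aryl group, so both carbinol epimers converge on the more stable 2,3-trans (2S,3S) dihydrobenzofuran.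

Step 9
Reactants: 17 (2S,3S)-5,7-dibromo-2-(2,4-dimethoxyphenyl)-3-(3,5-dimethoxyphenyl)-4-methoxy-6-[2-(4-methoxyphenyl)ethyl]-2,3-dihydro-1-benzofuran
Product: 18 (2S,3S)-2-(2,4-dimethoxyphenyl)-3-(3,5-dimethoxyphenyl)-4-methoxy-6-[2-(4-methoxyphenyl)ethyl]-2,3-dihydro-1-benzofuran
Conditions: H2 (1 atm), 10% Pd/C, Et3N (3 equiv), EtOAc/MeOH, rt
Reagents that add atoms: none
Why: Catalytic hydrogenolysis of the two aryl C–Br bonds is much faster than cleavage of the benzylic C2–O bond, all the more with triethylamine present to take up HBr and temper the catalyst, and no stereocentre is touched.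

Step 10
Reactants: 18 (2S,3S)-2-(2,4-dimethoxyphenyl)-3-(3,5-dimethoxyphenyl)-4-methoxy-6-[2-(4-methoxyphenyl)ethyl]-2,3-dihydro-1-benzofuran
Product: 19 (2S,3S)-2-(2,4-dihydroxyphenyl)-3-(3,5-dihydroxyphenyl)-6-[2-(4-hydroxyphenyl)ethyl]-2,3-dihydro-1-benzofuran-4-ol
Conditions: BBr3 (12 equiv), CH2Cl2, −78 °C → rt; then MeOH/H2O, 0 °C
Reagents that add atoms: none
Why: Lewis-acid ether cleavage removes all six methyl ethers, and the only acid-labile bond (C2–O) can at worst ionize reversibly and reclose to the favoured trans isomer while C3 stays untouched.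

**Compound list**

1 | 4-methoxystyrene | C=Cc1ccc(OC)cc1 | starting material
2 | 3-bromo-5-methoxyphenol | COc1cc(O)cc(Br)c1 | starting material
3 | 9-[2-(4-methoxyphenyl)ethyl]-9-borabicyclo[3.3.1]nonane (alkylborane) | COc1ccc(CCB2C3CCCC2CCC3)cc1 | intermediate
4 | 3-methoxy-5-[2-(4-methoxyphenyl)ethyl]phenol | COc1ccc(CCc2cc(O)cc(OC)c2)cc1 | intermediate
5 | 2,4-dibromo-5-methoxy-3-[2-(4-methoxyphenyl)ethyl]phenol | COc1ccc(CCc2c(Br)c(O)cc(OC)c2Br)cc1 | intermediate
6 | methyl (R)-lactate | C[C@@H](O)C(=O)OC | starting material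
7 | methyl (2S)-2-{2,4-dibromo-5-methoxy-3-[2-(4-methoxyphenyl)ethyl]phenoxy}propanoate | C[C@H](Oc1cc(OC)c(Br)c(CCc2ccc(OC)cc2)c1Br)C(=O)OC | intermediate
8 | (2S)-2-{2,4-dibromo-5-methoxy-3-[2-(4-methoxyphenyl)ethyl]phenoxy}propanal | C[C@H](Oc1cc(OC)c(Br)c(CCc2ccc(OC)cc2)c1Br)C=O | intermediate
9 | diethyl (3,5-dimethoxybenzyl)phosphonate | CCOP(=O)(Cc1cc(OC)cc(OC)c1)OCC | starting material
10 | 1,3-dibromo-4-{[(2S,3E)-4-(3,5-dimethoxyphenyl)but-3-en-2-yl]oxy}-6-methoxy-2-[2-(4-methoxyphenyl)ethyl]benzene | C[C@H](Oc1cc(OC)c(Br)c(CCc2ccc(OC)cc2)c1Br)/C=C/c1cc(OC)cc(OC)c1 | intermediate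
11 | 2,4-dibromo-6-[(2E)-1-(3,5-dimethoxyphenyl)but-2-en-1-yl]-5-methoxy-3-[2-(4-methoxyphenyl)ethyl]cyclohexa-2,4-dien-1-one (ortho-dienone; side-chain centre as in 12, ring C6 unassigned) | O=C1C(Br)=C(CCc2ccc(OC)cc2)C(Br)=C(OC)C1[C@H](c1cc(OC)cc(OC)c1)/C=C/C | intermediate
12 | 4,6-dibromo-2-[(1S,2E)-1-(3,5-dimethoxyphenyl)but-2-en-1-yl]-3-methoxy-5-[2-(4-methoxyphenyl)ethyl]phenol | Oc1c(Br)c(CCc2ccc(OC)cc2)c(Br)c(OC)c1[C@H](c1cc(OC)cc(OC)c1)/C=C/C | intermediate
13 | (2S)-2-{3,5-dibromo-2-hydroxy-6-methoxy-4-[2-(4-methoxyphenyl)ethyl]phenyl}-2-(3,5-dimethoxyphenyl)acetaldehyde (hydroxy-aldehyde) | Oc1c(Br)c(CCc2ccc(OC)cc2)c(Br)c(OC)c1[C@H](c1cc(OC)cc(OC)c1)C=O | intermediate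
14 | (3S)-5,7-dibromo-3-(3,5-dimethoxyphenyl)-4-methoxy-6-[2-(4-methoxyphenyl)ethyl]-2,3-dihydro-1-benzofuran-2-ol (both C2 epimers) | COc1ccc(CCc2c(Br)c(OC)c3c(c2Br)OC(O)[C@H]3c2cc(OC)cc(OC)c2)cc1 | intermediate
15 | 2,4-dimethoxyphenylmagnesium bromide | COc1ccc([Mg]Br)c(OC)c1 | starting material
16 | (2S)-2-{3,5-dibromo-2-hydroxy-6-methoxy-4-[2-(4-methoxyphenyl)ethyl]phenyl}-1-(2,4-dimethoxyphenyl)-2-(3,5-dimethoxyphenyl)ethan-1-ol (diol; both C1 epimers) | Oc1c(Br)c(CCc2ccc(OC)cc2)c(Br)c(OC)c1[C@H](c1cc(OC)cc(OC)c1)C(O)c1ccc(OC)cc1OC | intermediate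
17 | (2S,3S)-5,7-dibromo-2-(2,4-dimethoxyphenyl)-3-(3,5-dimethoxyphenyl)-4-methoxy-6-[2-(4-methoxyphenyl)ethyl]-2,3-dihydro-1-benzofuran | COc1ccc(CCc2c(Br)c(OC)c3c(c2Br)O[C@H](c2ccc(OC)cc2OC)[C@H]3c2cc(OC)cc(OC)c2)cc1 | intermediate
18 | (2S,3S)-2-(2,4-dimethoxyphenyl)-3-(3,5-dimethoxyphenyl)-4-methoxy-6-[2-(4-methoxyphenyl)ethyl]-2,3-dihydro-1-benzofuran | COc1ccc(CCc2cc(OC)c3c(c2)O[C@H](c2ccc(OC)cc2OC)[C@H]3c2cc(OC)cc(OC)c2)cc1 | intermediate
19 | (2S,3S)-2-(2,4-dihydroxyphenyl)-3-(3,5-dihydroxyphenyl)-6-[2-(4-hydroxyphenyl)ethyl]-2,3-dihydro-1-benzofuran-4-ol (CNP0329616.1) | Oc1ccc(CCc2cc(O)c3c(c2)O[C@H](c2ccc(O)cc2O)[C@H]3c2cc(O)cc(O)c2)cc1 | target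

**Step count and risks**

Total steps: 10. Longest linear sequence: 10 steps (1 and 2 to 19); 6, 9 and 15 are bought and enter directly.

Risk 1, step 6 (Claisen rearrangement). The ether is secondary, allylic and styrenyl, and the dibromophenoxide is a good leaving group, so at 180 °C ion-pair dissociation could erode the chirality transfer or give [1,3] products. Any Z isomer of 12 carries the opposite C3 configuration and must be removed by chromatography before ozonolysis. The fallback replaces the sigmatropic transfer by a copper-mediated anti-SN2′ arylation; it sets out from 5 and comes back at 12.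
- Cross-metathesis of (R)-but-3-en-2-ol with 3,5-dimethoxystyrene (second-generation Hoveyda–Grubbs catalyst) gives (2R,3E)-4-(3,5-dimethoxyphenyl)but-3-en-2-ol F1.
- Picolinoyl chloride and Et3N convert it into (2R,3E)-4-(3,5-dimethoxyphenyl)but-3-en-2-yl pyridine-2-carboxylate F2.
- Phenol 5 is protected (MOMCl, iPr2NEt) as 1,3-dibromo-4-methoxy-6-(methoxymethoxy)-2-[2-(4-methoxyphenyl)ethyl]benzene F3.
- Its only ring C–H, between the two oxygens, is metalated with lithium 2,2,6,6-tetramethylpiperidide (THF, −78 °C), transmetalated with MgBr2·OEt2 and coupled with F2 in the presence of CuBr·SMe2.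
- Anti attack on the (R) picolinate gives the same (S,E) centre as the syn [3,3] shift of the (S) ether, as the methoxymethyl ether of 12 F4.
- HCl in MeOH then gives 12.

Risk 2, step 8 (aryl addition and ring closure). The α,α-diaryl aldehyde can enolize instead of adding, the lactol can dehydrate to a 3-arylbenzofuran, and the benzylic cation can lose the C3 proton to a triarylethene or be intercepted by 1,3-dimethoxybenzene. The fallback avoids any basic organometallic; it sets out from 14 and comes back at 17.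
- Acetylation (Ac2O, pyridine, DMAP) gives (3S)-5,7-dibromo-3-(3,5-dimethoxyphenyl)-4-methoxy-6-[2-(4-methoxyphenyl)ethyl]-2,3-dihydro-1-benzofuran-2-yl acetate F5.
- BF3·OEt2 in CH2Cl2 at −78 °C with 1,3-dimethoxybenzene (5 equiv) generates the benzofuranyl oxocarbenium ion, which undergoes Friedel–Crafts capture at C4 of the arene, trans to the C3 aryl group, to give 17 directly.

Risk 3, step 10 (sixfold demethylation). BBr3 can open the C2–O bond, and the resulting cation can alkylate the electron-rich C5 and C7 positions of ring A of another molecule. The fallback reverses the last two operations; it sets out from 17 and comes back at 19.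
- BBr3 is applied to 17 while the bromines still block C5 and C7, giving (2S,3S)-5,7-dibromo-2-(2,4-dihydroxyphenyl)-3-(3,5-dihydroxyphenyl)-6-[2-(4-hydroxyphenyl)ethyl]-2,3-dihydro-1-benzofuran-4-ol F6.
- Hydrogenolysis (H2, 10% Pd/C, Et3N, MeOH) then removes the bromines and delivers 19.

**Further compounds**

F1 | step 6 | (2R,3E)-4-(3,5-dimethoxyphenyl)but-3-en-2-ol | C[C@@H](O)/C=C/c1cc(OC)cc(OC)c1
F2 | step 6 | (2R,3E)-4-(3,5-dimethoxyphenyl)but-3-en-2-yl pyridine-2-carboxylate | C[C@@H](OC(=O)c1ccccn1)/C=C/c1cc(OC)cc(OC)c1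
F3 | step 6 | 1,3-dibromo-4-methoxy-6-(methoxymethoxy)-2-[2-(4-methoxyphenyl)ethyl]benzene | COCOc1cc(OC)c(Br)c(CCc2ccc(OC)cc2)c1Br
F4 | step 6 | methoxymethyl ether of 12: 1,5-dibromo-3-[(1S,2E)-1-(3,5-dimethoxyphenyl)but-2-en-1-yl]-2-methoxy-4-(methoxymethoxy)-6-[2-(4-methoxyphenyl)ethyl]benzene | COCOc1c(Br)c(CCc2ccc(OC)cc2)c(Br)c(OC)c1[C@H](c1cc(OC)cc(OC)c1)/C=C/C
F5 | step 8 | (3S)-5,7-dibromo-3-(3,5-dimethoxyphenyl)-4-methoxy-6-[2-(4-methoxyphenyl)ethyl]-2,3-dihydro-1-benzofuran-2-yl acetate | COc1ccc(CCc2c(Br)c(OC)c3c(c2Br)OC(OC(C)=O)[C@H]3c2cc(OC)cc(OC)c2)cc1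
F6 | step 10 | (2S,3S)-5,7-dibromo-2-(2,4-dihydroxyphenyl)-3-(3,5-dihydroxyphenyl)-6-[2-(4-hydroxyphenyl)ethyl]-2,3-dihydro-1-benzofuran-4-ol | Oc1ccc(CCc2c(Br)c(O)c3c(c2Br)O[C@H](c2ccc(O)cc2O)[C@H]3c2cc(O)cc(O)c2)cc1
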